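## Structural features

The target 19 is a flavanone: ring A, a phloroglucinol-type benzene, is fused to the dihydropyranone ring C, and ring B, a 3-methoxy-4,5-dihydroxyphenyl group, is attached to C2 through the single bond C2–C1'. Ring A is substituted everywhere except C8: C4a carries the C4 ketone, the C5 and C7 hydroxyls flank the (E)-geranyl chain on C6, and C8a carries the ring oxygen O1, which therefore stands para to the geranyl group. The only stereocentre is C2 (S; O1 > C1' > C3 > H); it has no stereogenic neighbour and is at once benzylic, α to O1 and β to the ketone. This makes it fragile: ring C opens reversibly to the chalcone by retro-oxa-Michael reaction (or to a para-quinone methide from the 4'-phenoxide), so base racemises it. The geranyl alkenes are the second weak point, because acid closes them onto the neighbouring phenols and electrophilic oxidants attack them; the four free phenols are also oxidant-sensitive. The real difficulty is twofold: the 6- versus 8-geranyl regiochemistry of the crowded ring A, and the absolute configuration of an isolated, labile centre. The key step uses the fact that C2 is bonded to O1 and to ring B: with O1–C2 in place and C2–C3 open, C2 is the methylene of an aryl benzyl ether. Its two enantiotopic C–H bonds are activated by O1 and ring B and lie six atoms from a carbenoid at C3.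

## Logic of the disconnections

19 ⇒ 18. The four O–Si bonds are cut. All four phenols carry the same silyl group, so one buffered fluoride treatment releases them without acid (geranyl) or base (C2). The forward step must avoid any build-up of phenoxide.

18 ⇒ 17. The C2–C3 bond is cut and ring C is opened. Stereogenic C2 becomes a prochiral benzylic methylene and the precursor is an achiral diazoketone. The carbenoid must insert into the pro-S C–H bond and must not be diverted by lone pairs, alkenes or other activated C–H bonds. For that reason 17 contains no acetal-type protecting group (an O–CH2–O hydrogen on O5 would compete in its own six-membered insertion), and O5 carries a bulky silyl group.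

17 ⇒ 15 (through 16) ⇒ 14. The C3–C4 bond is cut (acylation of a diazomethane equivalent), then the C4 oxidation level is lowered to the aldehyde. This removes the sensitive diazo group and leaves a stable benzaldehyde. The acid must be activated under neutral conditions, since the electron-rich benzyl ether and the diazoketone are acid-labile. The oxidation must spare two trisubstituted alkenes.

14 ⇒ 10 + 13. The O1–C2 ether bond is cut, which divides the molecule into its ring A and ring B halves. A redox condensation of a phenol with a benzylic alcohol is planned instead of a base-mediated alkylation, because aryl silyl ethers do not tolerate carbonate bases well. It requires that 10 has exactly one free phenol.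

13 ⇒ 12 ⇒ 11. Only functional-group changes are involved (reduction, silylation). The ring B half comes in two steps from a commercial aldehyde.

10 ⇒ 9. The C4a–CHO bond is cut. In 9 the two positions ortho to the single free phenol are equivalent by symmetry and the para position holds the geranyl chain. Formylation can therefore only lead to the 6-geranyl pattern; this is where the regiochemistry of ring A is settled.

9 ⇒ 7 (through 8). The C8a–O bond is traced back to a C–Cl bond. The halogen is a masked phenol that distinguishes the future O1 from O5 and O7 from the first step onwards. The forward step must convert an electron-rich aryl chloride without touching alkenes or silyl ethers.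

7 ⇒ 6 ⇒ 5. The acetal groups are exchanged for silyl groups. Acetals are needed to direct the metalation and silyl ethers are needed for the carbenoid step. The exchange is placed early, on the smallest intermediate, where the chloride is inert to it.

5 ⇒ 2 + 3 (through 4). The aryl–geranyl C–C bond is cut. Metalation between two cooperating acetal oxygens fixes the chain between O5 and O7. A chloride, unlike a bromide, survives n-BuLi. The allylation must occur at the primary carbon of 3 with retention of the E geometry.

2 ⇒ 1. The two O–CH2 bonds are cut, leading to a commercial symmetric resorcinol.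

## Other disconnections considered

Alternative 1: The cut runs through O1–C2 and C3–C4. In the forward sense the salicylaldehyde A2 would be activated in situ with trimethyl orthoformate and a chiral phosphoric acid as its methoxy-substituted ortho-quinone methide. That heterodiene would add the ring B styrene A3 in an inverse-demand [4+2] to give the 2,4-cis-4-methoxyflavan A1.
- In its favour: two bonds and ring C are formed in one convergent step, no diazo compound is needed, and the electron-rich styrene matches the electron-poor heterodiene.
- Against it here: A1 is at the wrong oxidation level at C4, so one of the two new stereocentres must be destroyed by hydrolysis and oxidation. The chiral phosphate would have to control a cationic heterodiene flanked by a bulky C5 substituent. The acid medium threatens the acetals, the styrene and the geranyl alkenes, and four acetal groups must finally be removed with acid next to the geranyl chain.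
- Comparison: on structure it is the better plan in convergence and bonds formed. On ring A regiochemistry it is equal, since A2 needs the same symmetric-phenol device but could come directly from 5 without a protecting-group exchange. On step economy it should be equal or about three steps shorter. On mechanism the chosen plan is preferred, because its ring closure gives the ketone directly and runs under neutral conditions. The enantiocontrol is uncertain in both.

Alternative 2: The cut is C4–C4a. The (S)-3-aryl-3-aryloxypropanoic acid A5, activated as a mixed anhydride, would acylate one of the two equivalent ortho carbons of its aryloxy ring to give the flavanone diacetate A4.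
- In its favour: the aryloxy ring is symmetric, so regiochemistry is as secure as in the chosen plan (equal). The ring closure onto a phloroglucinol-type ring is easy, and no carbenoid chemoselectivity question arises (better).
- Against it here: the stereocentre must be made before the ring closure, most simply by Mitsunobu inversion of a secondary benzylic alcohol with 9, where electron-rich benzylic centres tend to ionise. In A5 the same centre is a doubly activated benzylic aryl ether β to an activated acyl group, open to ionisation and to β-elimination of the aryloxide. Ring B must be deactivated as a diacetate, whose removal at the flavanone stage calls for basic or nucleophilic conditions that endanger C2. Acid activation also threatens the silyl ethers and the geranyl alkenes.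
- Comparison: step count is equal or one or two steps longer (two kinds of deprotection). The stereochemical integrity is the weaker point compared with setting C2 last under neutral conditions.

Alternative 3: The cut is C8a–O1. The anti-1,3-diol A7, with a bromide at C8a, would be cyclised by an Ullmann-type C–O coupling (CuI, a diamine or phenanthroline ligand, base; monovalent copper) to the 2,4-cis-flavan-4-ol A6.
- In its favour: the C2 configuration would come from dependable carbonyl chemistry (asymmetric aldol or reduction, then 1,3-anti reduction) with a predictable sense, and the ring closure does not touch it (better than the chosen plan). Only the C2 hydroxyl can close a six-membered ring, so chemoselectivity is built in. A bromide from 5-bromoresorcinol could be used as such, with no halide-to-phenol conversion (better).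
- Against it here: the C4 carbinol is built with control only to be oxidised. The coupling must take place at a di-ortho-substituted, electron-rich aryl bromide with a secondary alkoxide under hot basic conditions. The side chain and the geranyl group must be installed by metalations on a ring that carries bromine. Four acetal groups must be removed with acid at the end.
- Comparison: about three or four steps longer and poorer in redox economy; mechanistically more predictable in absolute configuration but harsher in the ring-closing step.

Key step: step 12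

Remark: 1, 3 and 11 are taken as purchasable; chlorine replaces bromine as the masked phenol of ring A because it must survive n-BuLi, and all four phenols are carried as silyl ethers because acetal C–H bonds would compete for the carbenoid. Geranyl = (2E)-3,7-dimethylocta-2,6-dienyl; TBS = tert-butyldimethylsilyl.

## Route

Step 1
Reactants: 1 5-chlororesorcinol
Product: 2 1-chloro-3,5-bis(methoxymethoxy)benzene
Conditions: MOMCl, i-Pr2NEt, CH2Cl2, 0 °C → rt
Reagents that add atoms: chloromethyl methyl ether (MOMCl), COCCl
Why: Williamson-type O-alkylation of both phenols; the two acetal oxygens become the cooperating directing groups of step 2, and the C–Cl bond is inert to alkyllithium exchange.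

Step 2
Reactants: 2 1-chloro-3,5-bis(methoxymethoxy)benzene; 3 geranyl bromide
Product: 5 5-chloro-2-geranyl-1,3-bis(methoxymethoxy)benzene, via aryllithium 4 (not isolated)
Conditions: n-BuLi, THF, −20 → 0 °C; CuBr·SMe2, −78 → −40 °C; 3, −78 °C → rt
Reagents that add atoms: n-butyllithium, [Li]CCCC (lithium of 4 only)
Why: Directed ortho-metalation at the only carbon flanked by two acetal oxygens (para to chlorine, so no aryne can form from 4), then copper-mediated SN2 allylation at the primary carbon of 3, which should keep the E-alkene and give the linear geranyl arene.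

Step 3
Reactants: 5 5-chloro-2-geranyl-1,3-bis(methoxymethoxy)benzene
Product: 6 5-chloro-2-geranylbenzene-1,3-diol
Conditions: HCl (2 M), MeOH, 40 °C
Reagents that add atoms: none
Why: Acid-catalysed acetal methanolysis, which is far faster than protonation of the trisubstituted alkenes under these dilute conditions; the chlorine also lowers the nucleophilicity of the phenols towards the chain.

Step 4
Reactants: 6 5-chloro-2-geranylbenzene-1,3-diol
Product: 7 5-chloro-2-geranyl-1,3-bis(tert-butyldimethylsilyloxy)benzene
Conditions: TBSCl, imidazole, DMF, rt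
Reagents that add atoms: tert-butyldimethylsilyl chloride (TBSCl), CC(C)(C)[Si](C)(C)Cl
Why: Standard imidazole-promoted silylation of phenols; it installs on the future O5 and O7 a group with no C–H bond next to oxygen.

Step 5
Reactants: 7 5-chloro-2-geranyl-1,3-bis(tert-butyldimethylsilyloxy)benzene
Product: 9 4-geranyl-3,5-bis(tert-butyldimethylsilyloxy)phenol, via pinacol boronate 8 (not isolated)
Conditions: B2pin2, Pd2(dba)3, XPhos, KOAc, dioxane, 100 °C; then NaBO3·4H2O, THF/H2O, rt
Reagents that add atoms: bis(pinacolato)diboron, CC1(C)OB(OC1(C)C)B1OC(C)(C)C(C)(C)O1 (boron and pinacol of 8 only); sodium perborate, [Na+].[Na+].O[B-]1(O)OO[B-](O)(O)OO1 (the phenol oxygen of 9)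
Why: Miyaura borylation of the unhindered aryl chloride (oxidative addition to zerovalent palladium assisted by XPhos, acetate-assisted transmetalation) followed by ipso-oxidation of the C–B bond with 1,2-aryl shift from boron to oxygen; isolated trisubstituted alkenes and aryl silyl ethers should be inert to both stages.

Step 6
Reactants: 9 4-geranyl-3,5-bis(tert-butyldimethylsilyloxy)phenol
Product: 10 5-geranyl-2-hydroxy-4,6-bis(tert-butyldimethylsilyloxy)benzaldehyde
Conditions: MgCl2, Et3N, (CH2O)n, MeCN, 70 °C
Reagents that add atoms: paraformaldehyde (formaldehyde), C=O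
Why: Casnati–Skattebøl ortho-formylation: the magnesium phenoxide delivers formaldehyde to an ortho carbon and a second formaldehyde oxidises the benzylic alkoxide by hydride transfer. The two ortho positions of 9 are equivalent and the para position is blocked, so only the 6-geranyl substitution pattern can result.

Step 7
Reactants: 11 5-hydroxyvanillin
Product: 12 3,4-bis(tert-butyldimethylsilyloxy)-5-methoxybenzaldehyde
Conditions: TBSCl, imidazole, DMF, rt
Reagents that add atoms: tert-butyldimethylsilyl chloride (TBSCl), CC(C)(C)[Si](C)(C)Cl
Why: Imidazole-promoted silylation of both phenols of the catechol unit, a routine protection of 3,4-dihydroxybenzaldehydes.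

Step 8
Reactants: 12 3,4-bis(tert-butyldimethylsilyloxy)-5-methoxybenzaldehyde
Product: 13 [3,4-bis(tert-butyldimethylsilyloxy)-5-methoxyphenyl]methanol
Conditions: NaBH4, THF/EtOH, 0 °C
Reagents that add atoms: none
Why: Borohydride reduction of an aromatic aldehyde; aryl silyl ethers should survive the short, cold reaction.

Step 9
Reactants: 10 5-geranyl-2-hydroxy-4,6-bis(tert-butyldimethylsilyloxy)benzaldehyde; 13 [3,4-bis(tert-butyldimethylsilyloxy)-5-methoxyphenyl]methanol
Product: 14 2-{[3,4-bis(tert-butyldimethylsilyloxy)-5-methoxyphenyl]methoxy}-5-geranyl-4,6-bis(tert-butyldimethylsilyloxy)benzaldehyde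
Conditions: PPh3, DIAD, THF, 0 °C → rt
Reagents that add atoms: none
Why: Mitsunobu etherification: the acidic salicylaldehyde phenol displaces the oxyphosphonium derivative of the primary benzylic alcohol. The medium is neutral, so no silyl ether is exposed to carbonate or alkoxide, and 10 offers only one free phenol.

Step 10
Reactants: 14 2-{[3,4-bis(tert-butyldimethylsilyloxy)-5-methoxyphenyl]methoxy}-5-geranyl-4,6-bis(tert-butyldimethylsilyloxy)benzaldehyde
Product: 15 2-{[3,4-bis(tert-butyldimethylsilyloxy)-5-methoxyphenyl]methoxy}-5-geranyl-4,6-bis(tert-butyldimethylsilyloxy)benzoic acid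
Conditions: NaClO2, NaH2PO4, 2-methyl-2-butene (30 equiv), t-BuOH/THF/H2O, 0 °C → rt
Reagents that add atoms: sodium chlorite, [Na+].[O-]Cl=O
Why: Pinnick oxidation: chlorous acid adds to the aldehyde and fragments to the acid and HOCl, which the large excess of sacrificial alkene should intercept before it reaches the geranyl alkenes or the electron-rich rings; the buffer (about pH 4) is tolerated by aryl silyl ethers.

Step 11
Reactants: 15 2-{[3,4-bis(tert-butyldimethylsilyloxy)-5-methoxyphenyl]methoxy}-5-geranyl-4,6-bis(tert-butyldimethylsilyloxy)benzoic acid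
Product: 17 2-diazo-1-{2-{[3,4-bis(tert-butyldimethylsilyloxy)-5-methoxyphenyl]methoxy}-5-geranyl-4,6-bis(tert-butyldimethylsilyloxy)phenyl}ethan-1-one, via acid chloride 16 (not isolated)
Conditions: 1-chloro-N,N,2-trimethylprop-1-en-1-amine, CH2Cl2, 0 °C → rt; then TMSCHN2, CaO, THF/MeCN, 0 °C → rt
Reagents that add atoms: 1-chloro-N,N,2-trimethylprop-1-en-1-amine, CC(C)=C(Cl)N(C)C (chlorine of 16 only); trimethylsilyldiazomethane, C[Si](C)(C)C=[N+]=[N-] (the CHN2 unit)
Why: The α-chloroenamine converts the acid into its chloride without releasing HCl; C-acylation of the silyl diazomethane and loss of the silyl group to chloride (first stage of an Arndt–Eistert sequence) then give the diazomethyl ketone. CaO scavenges traces of acid that would otherwise debenzylate the ortho-alkoxy diazoketone.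

Step 12
Reactants: 17 2-diazo-1-{2-{[3,4-bis(tert-butyldimethylsilyloxy)-5-methoxyphenyl]methoxy}-5-geranyl-4,6-bis(tert-butyldimethylsilyloxy)phenyl}ethan-1-one
Product: 18 (2S)-2-[3,4-bis(tert-butyldimethylsilyloxy)-5-methoxyphenyl]-6-geranyl-5,7-bis(tert-butyldimethylsilyloxy)chroman-4-one
Conditions: Rh2(PTTL)4 (2 mol%, whichever enantiomer leads to the 2S ketone), 4 Å MS, toluene, −20 → 0 °C, slow addition of 17
Reagents that add atoms: none
Why: Rh2(PTTL)4 (dirhodium tetrakis[N-phthaloyl-tert-leucinate], divalent rhodium) takes N2 from 17 to give an electrophilic acylcarbenoid at C3, which inserts into one benzylic C–H bond of the O1–CH2–aryl group through a concerted, asynchronous three-centre transition state with hydride-shift character and retention at carbon, forming C2–C3; the closest known reaction type is the dirhodium carboxylate-catalysed asymmetric intramolecular C–H insertion of ortho-alkoxyaryl diazoketones to 2-substituted chroman-4-ones. Ring C closes as a six-membered ring by 1,6-insertion, the usual 1,5-mode being excluded because the fifth atom is O1 and carries no hydrogen. C2 is set by the catalyst alone: the chiral pocket of the four phthalimido-tert-leucinate ligands must present the pro-S hydrogen, and because the sense of induction cannot be derived with certainty for this substrate, the first run should show which of the two mirror-image complexes delivers 18. The step needs chemoselectivity for C–H insertion over oxonium ylide formation at O1 (which would end in a 1,2-benzyl shift), over attack at O5, over cyclopropanation and over carbene dimerisation. In 17 the reacting C–H bond is doubly activated (α to O1, benzylic to the para-silyloxy ring B), the O1 lone pairs are delocalised into ring A and shielded by the bulky ligands, O5 bears a bulky silyl group without any α-oxy C–H, no acetal C–H remains in the molecule, and the geranyl alkenes stand meta to the acyl group and cannot reach C3. Slow addition to dilute catalyst in a non-polar solvent at low temperature should keep carbene dimerisation and ylide formation down.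

Step 13
Reactants: 18 (2S)-2-[3,4-bis(tert-butyldimethylsilyloxy)-5-methoxyphenyl]-6-geranyl-5,7-bis(tert-butyldimethylsilyloxy)chroman-4-one
Product: 19 (2S)-2-(3,4-dihydroxy-5-methoxyphenyl)-6-geranyl-5,7-dihydroxychroman-4-one (CNP0110161.1)
Conditions: TBAF, AcOH (1:1, 6 equiv), THF, 0 °C → rt
Reagents that add atoms: none
Why: Fluoride cleavage of all four aryl O–Si bonds in one operation; the acetic acid buffer protonates each phenoxide as it forms, so neither retro-oxa-Michael opening nor quinone methide formation should erode C2, and no acid strong enough to cyclise the geranyl chain is present.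

## Compound list

1 | 5-chlororesorcinol (5-chlorobenzene-1,3-diol) | Oc1cc(O)cc(Cl)c1 | starting material
2 | 1-chloro-3,5-bis(methoxymethoxy)benzene | COCOc1cc(Cl)cc(OCOC)c1 | intermediate
3 | geranyl bromide, (2E)-1-bromo-3,7-dimethylocta-2,6-diene | CC(C)=CCC/C(C)=C/CBr | starting material
4 | 4-chloro-2,6-bis(methoxymethoxy)phenyllithium | [Li]c1c(OCOC)cc(Cl)cc1OCOC | intermediate
5 | 5-chloro-2-geranyl-1,3-bis(methoxymethoxy)benzene | COCOc1cc(Cl)cc(OCOC)c1C/C=C(\C)CCC=C(C)C | intermediate
6 | 5-chloro-2-geranylbenzene-1,3-diol | Oc1cc(Cl)cc(O)c1C/C=C(\C)CCC=C(C)C | intermediate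
7 | 5-chloro-2-geranyl-1,3-bis(tert-butyldimethylsilyloxy)benzene | CC(C)(C)[Si](C)(C)Oc1cc(Cl)cc(O[Si](C)(C)C(C)(C)C)c1C/C=C(\C)CCC=C(C)C | intermediate
8 | 2-[4-geranyl-3,5-bis(tert-butyldimethylsilyloxy)phenyl]-4,4,5,5-tetramethyl-1,3,2-dioxaborolane | CC(C)(C)[Si](C)(C)Oc1cc(B2OC(C)(C)C(C)(C)O2)cc(O[Si](C)(C)C(C)(C)C)c1C/C=C(\C)CCC=C(C)C | intermediate
9 | 4-geranyl-3,5-bis(tert-butyldimethylsilyloxy)phenol | CC(C)(C)[Si](C)(C)Oc1cc(O)cc(O[Si](C)(C)C(C)(C)C)c1C/C=C(\C)CCC=C(C)C | intermediate
10 | 5-geranyl-2-hydroxy-4,6-bis(tert-butyldimethylsilyloxy)benzaldehyde | O=Cc1c(O)cc(O[Si](C)(C)C(C)(C)C)c(C/C=C(\C)CCC=C(C)C)c1O[Si](C)(C)C(C)(C)C | intermediate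
11 | 5-hydroxyvanillin (3,4-dihydroxy-5-methoxybenzaldehyde) | COc1cc(C=O)cc(O)c1O | starting material
12 | 3,4-bis(tert-butyldimethylsilyloxy)-5-methoxybenzaldehyde | COc1cc(C=O)cc(O[Si](C)(C)C(C)(C)C)c1O[Si](C)(C)C(C)(C)C | intermediate
13 | [3,4-bis(tert-butyldimethylsilyloxy)-5-methoxyphenyl]methanol | COc1cc(CO)cc(O[Si](C)(C)C(C)(C)C)c1O[Si](C)(C)C(C)(C)C | intermediate
14 | 2-{[3,4-bis(tert-butyldimethylsilyloxy)-5-methoxyphenyl]methoxy}-5-geranyl-4,6-bis(tert-butyldimethylsilyloxy)benzaldehyde | COc1cc(COc2cc(O[Si](C)(C)C(C)(C)C)c(C/C=C(\C)CCC=C(C)C)c(O[Si](C)(C)C(C)(C)C)c2C=O)cc(O[Si](C)(C)C(C)(C)C)c1O[Si](C)(C)C(C)(C)C | intermediate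
15 | 2-{[3,4-bis(tert-butyldimethylsilyloxy)-5-methoxyphenyl]methoxy}-5-geranyl-4,6-bis(tert-butyldimethylsilyloxy)benzoic acid | COc1cc(COc2cc(O[Si](C)(C)C(C)(C)C)c(C/C=C(\C)CCC=C(C)C)c(O[Si](C)(C)C(C)(C)C)c2C(=O)O)cc(O[Si](C)(C)C(C)(C)C)c1O[Si](C)(C)C(C)(C)C | intermediate
16 | 2-{[3,4-bis(tert-butyldimethylsilyloxy)-5-methoxyphenyl]methoxy}-5-geranyl-4,6-bis(tert-butyldimethylsilyloxy)benzoyl chloride | COc1cc(COc2cc(O[Si](C)(C)C(C)(C)C)c(C/C=C(\C)CCC=C(C)C)c(O[Si](C)(C)C(C)(C)C)c2C(=O)Cl)cc(O[Si](C)(C)C(C)(C)C)c1O[Si](C)(C)C(C)(C)C | intermediate
17 | 2-diazo-1-{2-{[3,4-bis(tert-butyldimethylsilyloxy)-5-methoxyphenyl]methoxy}-5-geranyl-4,6-bis(tert-butyldimethylsilyloxy)phenyl}ethan-1-one | COc1cc(COc2cc(O[Si](C)(C)C(C)(C)C)c(C/C=C(\C)CCC=C(C)C)c(O[Si](C)(C)C(C)(C)C)c2C(=O)C=[N+]=[N-])cc(O[Si](C)(C)C(C)(C)C)c1O[Si](C)(C)C(C)(C)C | intermediate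
18 | (2S)-2-[3,4-bis(tert-butyldimethylsilyloxy)-5-methoxyphenyl]-6-geranyl-5,7-bis(tert-butyldimethylsilyloxy)chroman-4-one | COc1cc([C@@H]2CC(=O)c3c(cc(O[Si](C)(C)C(C)(C)C)c(C/C=C(\C)CCC=C(C)C)c3O[Si](C)(C)C(C)(C)C)O2)cc(O[Si](C)(C)C(C)(C)C)c1O[Si](C)(C)C(C)(C)C | intermediate
19 | (2S)-2-(3,4-dihydroxy-5-methoxyphenyl)-6-[(2E)-3,7-dimethylocta-2,6-dienyl]-5,7-dihydroxychroman-4-one | COc1cc([C@@H]2CC(=O)c3c(cc(O)c(C/C=C(\C)CCC=C(C)C)c3O)O2)cc(O)c1O | target

## Step count and least certain steps

Total step count: 13. Longest linear sequence: 11 steps (steps 1–6 and 9–13); the ring B branch (steps 7 and 8) joins at step 9.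

Step 12 (key step). The most likely failure is diversion of the carbenoid by the O1 lone pair: a five-membered oxonium ylide forms and the electron-rich benzyl group undergoes a 1,2-shift, because an acceptor-only carbenoid is highly electrophilic and the benzyl group migrates easily. The second is poor discrimination between the two enantiotopic hydrogens, for the same reason of high reactivity. Fallback, setting out from 10 and 12 and returning at 18:
- Addition of MeMgBr to 10 should give 1-[5-geranyl-2-hydroxy-4,6-bis(tert-butyldimethylsilyloxy)phenyl]ethan-1-ol F1.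
- MnO2 oxidation should give 1-[5-geranyl-2-hydroxy-4,6-bis(tert-butyldimethylsilyloxy)phenyl]ethan-1-one F2.
- Claisen–Schmidt condensation of F2 with 12 (pyrrolidine, EtOH) should give the (E)-2'-hydroxychalcone F3.
- 6-endo oxa-Michael closure (NaOAc, EtOH, heat) should give the racemic flavanone F4.
- Preparative HPLC on a polysaccharide chiral stationary phase would deliver 18; the unwanted antipode could be re-equilibrated through F3.

Step 10. The HOCl by-product may chlorinate or hydroxychlorinate the geranyl alkenes and the electron-rich rings if scavenging is incomplete, and the di-ortho-substituted aldehyde may oxidise slowly. Fallback, setting out from 14 and returning at 17 (it bypasses 15 and 16 and therefore also covers sluggish acylation of the hindered acid chloride in step 11):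
- MeMgBr should give the carbinol 1-{2-{[3,4-bis(tert-butyldimethylsilyloxy)-5-methoxyphenyl]methoxy}-5-geranyl-4,6-bis(tert-butyldimethylsilyloxy)phenyl}ethan-1-ol F5.
- Dess–Martin oxidation should give the corresponding methyl ketone F6.
- Trifluoroacetylation (LiN(SiMe3)2, CF3CO2CH2CF3, THF, −78 °C) should give the 4,4,4-trifluoro-1-arylbutane-1,3-dione F7.
- Detrifluoroacetylative diazo transfer (MsN3, Et3N, MeCN/H2O) should give 17.

Step 5. Slow oxidative addition of the electron-rich aryl chloride may lead to protodehalogenation, palladium hydride species may migrate the alkenes, and the oxidative work-up may cause some desilylation. Fallback, setting out from 7 and 13 and returning at 14 (bypassing 9 and 10):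
- Palladium-catalysed C–O coupling of 7 with 13 (Pd2(dba)3, RockPhos, Cs2CO3, toluene, 90 °C) should give the aryl benzyl ether 5-{[3,4-bis(tert-butyldimethylsilyloxy)-5-methoxyphenyl]methoxy}-2-geranyl-1,3-bis(tert-butyldimethylsilyloxy)benzene F8.
- Vilsmeier–Haack formylation (POCl3, DMF, 0 °C) at one of the two equivalent, triply oxygen-activated positions of ring A should give 14.

Step 2. The arylcopper species may attack the tertiary γ-carbon of the allylic bromide (SN2'), giving the branched isomer, or coupling may be incomplete at the di-ortho-substituted carbon. Fallback, setting out from 2 and 3 and returning at 5: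
- Lithiation of 2 as before and quenching with I2 should give 5-chloro-2-iodo-1,3-bis(methoxymethoxy)benzene F9.
- 3 with Bu3SnLi should give tributyl(geranyl)stannane F10.
- Stille coupling of F9 with F10 (Pd(PPh3)4, CsF, DMF, 80 °C), selective for the C–I bond, should give 5.

## Further compounds

F1 | step 12 | 1-[5-geranyl-2-hydroxy-4,6-bis(tert-butyldimethylsilyloxy)phenyl]ethan-1-ol (racemic) | CC(O)c1c(O)cc(O[Si](C)(C)C(C)(C)C)c(C/C=C(\C)CCC=C(C)C)c1O[Si](C)(C)C(C)(C)C
F2 | step 12 | 1-[5-geranyl-2-hydroxy-4,6-bis(tert-butyldimethylsilyloxy)phenyl]ethan-1-one | CC(=O)c1c(O)cc(O[Si](C)(C)C(C)(C)C)c(C/C=C(\C)CCC=C(C)C)c1O[Si](C)(C)C(C)(C)C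
F3 | step 12 | (2E)-3-[3,4-bis(tert-butyldimethylsilyloxy)-5-methoxyphenyl]-1-[5-geranyl-2-hydroxy-4,6-bis(tert-butyldimethylsilyloxy)phenyl]prop-2-en-1-one | COc1cc(/C=C/C(=O)c2c(O)cc(O[Si](C)(C)C(C)(C)C)c(C/C=C(\C)CCC=C(C)C)c2O[Si](C)(C)C(C)(C)C)cc(O[Si](C)(C)C(C)(C)C)c1O[Si](C)(C)C(C)(C)C
F4 | step 12 | racemic 2-[3,4-bis(tert-butyldimethylsilyloxy)-5-methoxyphenyl]-6-geranyl-5,7-bis(tert-butyldimethylsilyloxy)chroman-4-one | COc1cc(C2CC(=O)c3c(cc(O[Si](C)(C)C(C)(C)C)c(C/C=C(\C)CCC=C(C)C)c3O[Si](C)(C)C(C)(C)C)O2)cc(O[Si](C)(C)C(C)(C)C)c1O[Si](C)(C)C(C)(C)C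
F5 | step 10 | 1-{2-{[3,4-bis(tert-butyldimethylsilyloxy)-5-methoxyphenyl]methoxy}-5-geranyl-4,6-bis(tert-butyldimethylsilyloxy)phenyl}ethan-1-ol (racemic) | COc1cc(COc2cc(O[Si](C)(C)C(C)(C)C)c(C/C=C(\C)CCC=C(C)C)c(O[Si](C)(C)C(C)(C)C)c2C(C)O)cc(O[Si](C)(C)C(C)(C)C)c1O[Si](C)(C)C(C)(C)C
F6 | step 10 | 1-{2-{[3,4-bis(tert-butyldimethylsilyloxy)-5-methoxyphenyl]methoxy}-5-geranyl-4,6-bis(tert-butyldimethylsilyloxy)phenyl}ethan-1-one | COc1cc(COc2cc(O[Si](C)(C)C(C)(C)C)c(C/C=C(\C)CCC=C(C)C)c(O[Si](C)(C)C(C)(C)C)c2C(C)=O)cc(O[Si](C)(C)C(C)(C)C)c1O[Si](C)(C)C(C)(C)C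
F7 | step 10 | 4,4,4-trifluoro-1-{2-{[3,4-bis(tert-butyldimethylsilyloxy)-5-methoxyphenyl]methoxy}-5-geranyl-4,6-bis(tert-butyldimethylsilyloxy)phenyl}butane-1,3-dione | COc1cc(COc2cc(O[Si](C)(C)C(C)(C)C)c(C/C=C(\C)CCC=C(C)C)c(O[Si](C)(C)C(C)(C)C)c2C(=O)CC(=O)C(F)(F)F)cc(O[Si](C)(C)C(C)(C)C)c1O[Si](C)(C)C(C)(C)C
F8 | step 5 | 5-{[3,4-bis(tert-butyldimethylsilyloxy)-5-methoxyphenyl]methoxy}-2-geranyl-1,3-bis(tert-butyldimethylsilyloxy)benzene | COc1cc(COc2cc(O[Si](C)(C)C(C)(C)C)c(C/C=C(\C)CCC=C(C)C)c(O[Si](C)(C)C(C)(C)C)c2)cc(O[Si](C)(C)C(C)(C)C)c1O[Si](C)(C)C(C)(C)C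
F9 | step 2 | 5-chloro-2-iodo-1,3-bis(methoxymethoxy)benzene | COCOc1cc(Cl)cc(OCOC)c1I
F10 | step 2 | tributyl[(2E)-3,7-dimethylocta-2,6-dienyl]stannane | CCCC[Sn](CCCC)(CCCC)C/C=C(\C)CCC=C(C)C
A1 | alternative 1 | (2S,4S)-2,4-cis-6-geranyl-4-methoxy-2-[3-methoxy-4,5-bis(methoxymethoxy)phenyl]-5,7-bis(methoxymethoxy)chroman | COc1cc([C@@H]2C[C@H](OC)c3c(cc(OCOC)c(C/C=C(\C)CCC=C(C)C)c3OCOC)O2)cc(OCOC)c1OCOC
A2 | alternative 1 | 5-geranyl-2-hydroxy-4,6-bis(methoxymethoxy)benzaldehyde | O=Cc1c(O)cc(OCOC)c(C/C=C(\C)CCC=C(C)C)c1OCOC
A3 | alternative 1 | 5-ethenyl-1-methoxy-2,3-bis(methoxymethoxy)benzene | C=Cc1cc(OC)c(OCOC)c(OCOC)c1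
A4 | alternative 2 | (2S)-2-(3,4-diacetoxy-5-methoxyphenyl)-6-geranyl-5,7-bis(tert-butyldimethylsilyloxy)chroman-4-one | COc1cc([C@@H]2CC(=O)c3c(cc(O[Si](C)(C)C(C)(C)C)c(C/C=C(\C)CCC=C(C)C)c3O[Si](C)(C)C(C)(C)C)O2)cc(OC(C)=O)c1OC(C)=O
A5 | alternative 2 | (3S)-3-(3,4-diacetoxy-5-methoxyphenyl)-3-[4-geranyl-3,5-bis(tert-butyldimethylsilyloxy)phenoxy]propanoic acid | COc1cc([C@@H](Oc2cc(O[Si](C)(C)C(C)(C)C)c(C/C=C(\C)CCC=C(C)C)c(O[Si](C)(C)C(C)(C)C)c2)CC(=O)O)cc(OC(C)=O)c1OC(C)=O
A6 | alternative 3 | (2S,4S)-2,4-cis-6-geranyl-2-[3-methoxy-4,5-bis(methoxymethoxy)phenyl]-5,7-bis(methoxymethoxy)chroman-4-ol | COc1cc([C@@H]2C[C@H](O)c3c(cc(OCOC)c(C/C=C(\C)CCC=C(C)C)c3OCOC)O2)cc(OCOC)c1OCOC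
A7 | alternative 3 | (1S,3S)-anti-1-[2-bromo-5-geranyl-4,6-bis(methoxymethoxy)phenyl]-3-[3-methoxy-4,5-bis(methoxymethoxy)phenyl]propane-1,3-diol | COc1cc([C@@H](O)C[C@H](O)c2c(Br)cc(OCOC)c(C/C=C(\C)CCC=C(C)C)c2OCOC)cc(OCOC)c1OCOC
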